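**Plan**
1. Retrosynthesis cuts, in order: the two O–CH3 bonds on ring B and the six C–Br bonds at C3', C5' (both outer rings) and B3, B6; the two C4'–O bonds (back to C4'–Br); in each outer ring C1'–C2' and C5'–C6'; last, the two O–C(sp) bonds of a bis(ynol ether).
2. Forward: ring B is bought as 2,5-dimethoxybenzoquinone, reduced, O-dichlorovinylated and converted into a bis(ethynyl ether). Both outer benzene rings then form together from 3,5-dibromo-2-pyrone by [4+2] cycloaddition and CO2 loss.
3. Finish: C4'–Br to C4'–OH by borylation and oxidation, sixfold bromination, O-demethylation.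
4. Enabling feature: in each outer ring the ether carbon C1' lies between the brominated C2' and C6'–H. C1' and C6' therefore map onto an aryloxyalkyne and C2'–C5' onto pyrone C3–C6, with the pyrone C3 bromine landing on C2' and the C5 bromine marking C4' for the later hydroxyl.
5. Stereochemistry: the target is achiral and has no stereocentre. The E geometry of the dichlorovinyl ethers and the bridgehead centres of the cycloadduct are transient.

Key step: step 4

Remark: 3,5-dibromo-2H-pyran-2-one is taken as a purchasable reagent.
Remark: in the two-directional steps both arms are drawn as reacting together; half-reacted species are not numbered separately.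
Remark: outer-ring atoms are C1' (ether carbon) to C6'; ring B is the central ring, with B1/B4 carrying the aryloxy groups, B2/B5 the methoxy or hydroxy groups and B3/B6 the bromines.

**Route**

Step 1
Reactants: 1 2,5-dimethoxy-1,4-benzoquinone
Product: 2 2,5-dimethoxybenzene-1,4-diol
Conditions: Na2S2O4 (3 equiv), EtOAc/H2O, rt, Ar
Reagents that add atoms: none
Why: Reduction of a quinone to its hydroquinone by Na2S2O4 is a standard two-electron reduction, and the electron-rich diol is kept under argon and used at once to avoid re-oxidation.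

Step 2
Reactants: 2 2,5-dimethoxybenzene-1,4-diol; 3 trichloroethylene
Product: 5 1,4-bis{[(E)-1,2-dichloroethenyl]oxy}-2,5-dimethoxybenzene, via dichloroacetylene 4 (not isolated)
Conditions: 3 (3 equiv), K2CO3 (4 equiv), degassed DMF, 70 °C, Ar
Reagents that add atoms: none
Why: This is the known base-mediated O-dichlorovinylation of phenols, in which K2CO3 eliminates HCl from 3 to give dichloroacetylene in low concentration and each phenoxide adds to it in anti fashion, which fixes the E geometry (not needed later).

Step 3
Reactants: 5 1,4-bis{[(E)-1,2-dichloroethenyl]oxy}-2,5-dimethoxybenzene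
Product: 8 1,4-bis(ethynyloxy)-2,5-dimethoxybenzene, via bis(chloroethynyl) ether 6 (not isolated), via dilithium bis(acetylide) 7 (not isolated)
Conditions: n-BuLi (4.6 equiv), THF, −78 to −40 °C; sat. aq. NH4Cl, −78 °C; product kept as a cold solution and used at once
Reagents that add atoms: none
Why: The established dehydrochlorination and chlorine–lithium exchange of aryl dichlorovinyl ethers with n-BuLi should give the lithium alkynolate ethers, which a cold proton quench converts into the terminal ynol ethers, and ring B carries no halogen that n-BuLi could attack.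

Step 4
Reactants: 8 1,4-bis(ethynyloxy)-2,5-dimethoxybenzene; 9 3,5-dibromo-2H-pyran-2-one
Product: 11 1,4-bis(2,4-dibromophenoxy)-2,5-dimethoxybenzene, via twofold bridged lactone 10 (not isolated)
Conditions: 9 (5 equiv), 2,6-di-tert-butyl-4-methylphenol (cat.), toluene, slow addition of 8 at 70 °C, then 100 °C, dark, Ar (−2 CO2)
Reagents that add atoms: none
Why: Proposed new method: the electron-rich aryloxyalkyne should add across C3 and C6 of the electron-poor bromopyrone in an asynchronous inverse-electron-demand Diels–Alder reaction, the nucleophilic terminal alkyne carbon bonding to the electrophilic C6 and the oxygen-bearing carbon to the bromine-bearing C3, and the resulting 2-oxabicyclo[2.2.2]octa-5,7-dien-3-one should expel CO2 by retro-[4+2] at the same temperature. The closest known reactions are the cycloadditions of 3-bromo- and 3,5-dibromo-2-pyrone with enol ethers, which place the alkoxy-bearing carbon next to the brominated bridgehead, and the pyrone–alkyne Diels–Alder/decarboxylation route to benzenes; an aryl ethynyl ether has not been shown as the two-carbon partner. Each outer ring closes by an intermolecular [4+2] cycloaddition that forms C1'–C2' and C5'–C6' (four carbons from the pyrone, two from the alkyne) and becomes aromatic by CO2 extrusion without an oxidant. The bridgehead stereocentres of the adduct are transient and vanish on aromatisation, so no stereocontrol is needed. The step needs regioselectivity (bromine at C2' beside the ether carbon), which is secured by the matched polarisation of the ynol ether (nucleophilic at its terminal carbon) and the pyrone (electrophilic at C6, anion-stabilising at the brominated C3). Slow addition of the dienophile to an excess of the pyrone should let cycloaddition outrun oligomerisation of the ynol ether, and the two arms, insulated by ring B, react independently.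

Step 5
Reactants: 11 1,4-bis(2,4-dibromophenoxy)-2,5-dimethoxybenzene
Product: 12 1,4-bis[2-bromo-4-(4,4,5,5-tetramethyl-1,3,2-dioxaborolan-2-yl)phenoxy]-2,5-dimethoxybenzene
Conditions: B2pin2 (2.1 equiv), Pd(dppf)Cl2 (5 mol %), KOAc (6 equiv), 1,4-dioxane, 80 °C
Reagents that add atoms: bis(pinacolato)diboron, CC1(C)OB(OC1(C)C)B1OC(C)(C)C(C)(C)O1
Why: In this Miyaura borylation, oxidative addition of zerovalent palladium should occur at the C4' bromides, which have two ortho hydrogens, before the C2' bromides, which sit beside the bulky aryloxy group, and KOAc is too weak a base to start Suzuki coupling of the product.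

Step 6
Reactants: 12 1,4-bis[2-bromo-4-(4,4,5,5-tetramethyl-1,3,2-dioxaborolan-2-yl)phenoxy]-2,5-dimethoxybenzene
Product: 13 1,4-bis(2-bromo-4-hydroxyphenoxy)-2,5-dimethoxybenzene
Conditions: 30% aq. H2O2, NaOH (2.2 equiv), THF/H2O, 0 °C; then dilute HCl
Reagents that add atoms: hydrogen peroxide, OO
Why: Oxidation of an arylboronic ester by hydroperoxide, with 1,2-shift of the aryl group from boron to oxygen, is general, and aryl bromides, methyl ethers and diaryl ethers are inert to it.

Step 7
Reactants: 13 1,4-bis(2-bromo-4-hydroxyphenoxy)-2,5-dimethoxybenzene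
Product: 14 1,4-dibromo-2,5-dimethoxy-3,6-bis(2,3,5-tribromo-4-hydroxyphenoxy)benzene
Conditions: Br2 (6.2 equiv), AcOH/CH2Cl2, 0 °C to rt
Reagents that add atoms: bromine, BrBr
Why: In this electrophilic aromatic bromination the free C4' hydroxyls direct to both ortho positions C3' and C5' and the two open positions of the tetraoxygenated ring B are the next most electron-rich sites, whereas C6' (meta to the hydroxyl on a ring that then bears three bromines) should stay untouched at this stoichiometry.

Step 8
Reactants: 14 1,4-dibromo-2,5-dimethoxy-3,6-bis(2,3,5-tribromo-4-hydroxyphenoxy)benzene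
Product: 15 3,6-dibromo-2,5-bis(2,3,5-tribromo-4-hydroxyphenoxy)benzene-1,4-diol (CNP0163357.0)
Conditions: BBr3 (8 equiv), CH2Cl2, −78 °C to rt; degassed H2O, Ar
Reagents that add atoms: none
Why: Lewis-acid cleavage of aryl methyl ethers by BBr3 (bromide attacks the methyl group of the O–B complex) leaves diaryl ethers and aryl bromides intact, and work-up under argon protects the product hydroquinone from air oxidation.

**Compound list**
1 | 2,5-dimethoxy-1,4-benzoquinone | COC1=CC(=O)C(OC)=CC1=O | starting material
2 | 2,5-dimethoxybenzene-1,4-diol | COc1cc(O)c(OC)cc1O | intermediate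
3 | trichloroethylene | ClC=C(Cl)Cl | starting material
4 | dichloroacetylene | ClC#CCl | intermediate (not isolated)
5 | 1,4-bis{[(E)-1,2-dichloroethenyl]oxy}-2,5-dimethoxybenzene | COc1cc(O/C(Cl)=C\Cl)c(OC)cc1O/C(Cl)=C\Cl | intermediate
6 | 1,4-bis[(chloroethynyl)oxy]-2,5-dimethoxybenzene | COc1cc(OC#CCl)c(OC)cc1OC#CCl | intermediate (not isolated)
7 | dilithium bis(acetylide) of 1,4-bis(ethynyloxy)-2,5-dimethoxybenzene | COc1cc(OC#C[Li])c(OC)cc1OC#C[Li] | intermediate (not isolated)
8 | 1,4-bis(ethynyloxy)-2,5-dimethoxybenzene | COc1cc(OC#C)c(OC)cc1OC#C | intermediate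
9 | 3,5-dibromo-2H-pyran-2-one | O=C1OC=C(Br)C=C1Br | starting material
10 | 5,5'-[(2,5-dimethoxy-1,4-phenylene)bis(oxy)]bis(4,7-dibromo-2-oxabicyclo[2.2.2]octa-5,7-dien-3-one), mixture of stereoisomers | COc1cc(OC2=CC3OC(=O)C2(Br)C=C3Br)c(OC)cc1OC1=CC2OC(=O)C1(Br)C=C2Br | intermediate (not isolated)
11 | 1,4-bis(2,4-dibromophenoxy)-2,5-dimethoxybenzene | COc1cc(Oc2ccc(Br)cc2Br)c(OC)cc1Oc1ccc(Br)cc1Br | intermediate
12 | 1,4-bis[2-bromo-4-(4,4,5,5-tetramethyl-1,3,2-dioxaborolan-2-yl)phenoxy]-2,5-dimethoxybenzene | COc1cc(Oc2ccc(B3OC(C)(C)C(C)(C)O3)cc2Br)c(OC)cc1Oc1ccc(B2OC(C)(C)C(C)(C)O2)cc1Br | intermediate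
13 | 1,4-bis(2-bromo-4-hydroxyphenoxy)-2,5-dimethoxybenzene | COc1cc(Oc2ccc(O)cc2Br)c(OC)cc1Oc1ccc(O)cc1Br | intermediate
14 | 1,4-dibromo-2,5-dimethoxy-3,6-bis(2,3,5-tribromo-4-hydroxyphenoxy)benzene | COc1c(Br)c(Oc2cc(Br)c(O)c(Br)c2Br)c(OC)c(Br)c1Oc1cc(Br)c(O)c(Br)c1Br | intermediate
15 | 3,6-dibromo-2,5-bis(2,3,5-tribromo-4-hydroxyphenoxy)benzene-1,4-diol | Oc1c(Br)cc(Oc2c(O)c(Br)c(Oc3cc(Br)c(O)c(Br)c3Br)c(O)c2Br)c(Br)c1Br | target

**Count**
Total steps: 8. Longest linear sequence: 8 steps (1 to 15); compounds 3 and 9 are purchased.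

**Steps most likely to fail**

Step 4 (Proposed new method). What may go wrong: oligomerisation of the terminal ynol ether may outpace the cycloaddition, a stepwise polar addition may divert to open-chain products, or regiocontrol may be lost on one arm. The fallback uses known chemistry, sets out from 2 and comes back at 11. The two aryl–oxygen bonds are made by metal-free O-arylation of the bis(phenoxide) of 2 with the symmetrical diaryliodonium salt bis(2,4-dibromophenyl)iodonium chloride F1. This salt is prepared from 1,3-dibromobenzene and iodyl sulfate in H2SO4 and precipitated with NaCl. Heating 2 with F1 (2.2 equiv) and NaOH in degassed H2O/1,4-dioxane should transfer one 2,4-dibromophenyl group to each oxygen by ligand coupling at trivalent iodine, giving 11; the symmetrical salt leaves no choice of which aryl group is transferred.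

Step 5. What may go wrong: insufficient discrimination between the C4' and C2' bromides in the oxidative addition, giving mixtures of regioisomeric and over-borylated boronates across the two arms. The fallback sets out from 11 and comes back at 14. It rests instead on the reliable preference of bromine–lithium exchange for the bromide ortho to an ether oxygen.
- n-BuLi (2.1 equiv, Et2O, −78 °C) should give 1,4-bis(4-bromo-2-lithiophenoxy)-2,5-dimethoxybenzene F2, which is trapped with Me3SiCl as 1,4-bis[4-bromo-2-(trimethylsilyl)phenoxy]-2,5-dimethoxybenzene F3.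
- The only bromides left, at C4', are borylated (B2pin2, Pd(dppf)Cl2, KOAc, 1,4-dioxane, 80 °C) to 1,4-bis[4-(4,4,5,5-tetramethyl-1,3,2-dioxaborolan-2-yl)-2-(trimethylsilyl)phenoxy]-2,5-dimethoxybenzene F4.
- Oxidation (H2O2, NaOH, THF/H2O) gives 1,4-bis[4-hydroxy-2-(trimethylsilyl)phenoxy]-2,5-dimethoxybenzene F5.
- Br2 (8 equiv, AcOH/CH2Cl2) then brominates C3', C5', B3 and B6 and replaces each silyl group by bromine through ipso-bromodesilylation, giving 14.

Step 7. What may go wrong: the six brominations run at different rates, so substitution at the hindered ring B positions may lag while C6' begins to react, or Br2 may oxidise the tetraoxygenated ring B with loss of a methyl group. The fallback sets out from 11 and comes back at 14, and it separates the two bromination events.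
- Ring B is brominated first, on 11, where the outer rings are deactivated dibromoaryl ethers (Br2, 2.1 equiv, AcOH/CH2Cl2), giving 1,4-dibromo-2,5-bis(2,4-dibromophenoxy)-3,6-dimethoxybenzene F6.
- Miyaura borylation, in which the doubly flanked ring B bromides should resist oxidative addition, gives 1,4-dibromo-2,5-bis[2-bromo-4-(4,4,5,5-tetramethyl-1,3,2-dioxaborolan-2-yl)phenoxy]-3,6-dimethoxybenzene F7.
- Oxidation with H2O2/NaOH gives 1,4-dibromo-2,5-bis(2-bromo-4-hydroxyphenoxy)-3,6-dimethoxybenzene F8.
- Only the four fast phenol ortho-brominations remain (Br2, 4.1 equiv, AcOH/CH2Cl2, 0 °C), giving 14.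

**Further compounds**
F1 | step 4 | bis(2,4-dibromophenyl)iodonium chloride | Brc1ccc([I+]c2ccc(Br)cc2Br)c(Br)c1.[Cl-]
F2 | step 5 | 1,4-bis(4-bromo-2-lithiophenoxy)-2,5-dimethoxybenzene | COc1cc(Oc2ccc(Br)cc2[Li])c(OC)cc1Oc1ccc(Br)cc1[Li]
F3 | step 5 | 1,4-bis[4-bromo-2-(trimethylsilyl)phenoxy]-2,5-dimethoxybenzene | COc1cc(Oc2ccc(Br)cc2[Si](C)(C)C)c(OC)cc1Oc1ccc(Br)cc1[Si](C)(C)C
F4 | step 5 | 1,4-bis[4-(4,4,5,5-tetramethyl-1,3,2-dioxaborolan-2-yl)-2-(trimethylsilyl)phenoxy]-2,5-dimethoxybenzene | COc1cc(Oc2ccc(B3OC(C)(C)C(C)(C)O3)cc2[Si](C)(C)C)c(OC)cc1Oc1ccc(B2OC(C)(C)C(C)(C)O2)cc1[Si](C)(C)C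
F5 | step 5 | 1,4-bis[4-hydroxy-2-(trimethylsilyl)phenoxy]-2,5-dimethoxybenzene | COc1cc(Oc2ccc(O)cc2[Si](C)(C)C)c(OC)cc1Oc1ccc(O)cc1[Si](C)(C)C
F6 | step 7 | 1,4-dibromo-2,5-bis(2,4-dibromophenoxy)-3,6-dimethoxybenzene | COc1c(Br)c(Oc2ccc(Br)cc2Br)c(OC)c(Br)c1Oc1ccc(Br)cc1Br
F7 | step 7 | 1,4-dibromo-2,5-bis[2-bromo-4-(4,4,5,5-tetramethyl-1,3,2-dioxaborolan-2-yl)phenoxy]-3,6-dimethoxybenzene | COc1c(Br)c(Oc2ccc(B3OC(C)(C)C(C)(C)O3)cc2Br)c(OC)c(Br)c1Oc1ccc(B2OC(C)(C)C(C)(C)O2)cc1Br
F8 | step 7 | 1,4-dibromo-2,5-bis(2-bromo-4-hydroxyphenoxy)-3,6-dimethoxybenzene | COc1c(Br)c(Oc2ccc(O)cc2Br)c(OC)c(Br)c1Oc1ccc(O)cc1Br
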